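**Strategy.** The route rests on the C9–C10 bond of the cyclohexane C5–C10 (elemane numbering). C9 is a carbinol next to the quaternary C10 that carries the vinyl group C1=C2, which is the retron of an allylboration. The cis-fused γ-lactone (O–C12–C11–C7–C8) is made first by a proline aldol. It carries C9 as a dimethyl acetal on C8 and, on C7, a chain that ends in a (Z)-allylboronate, installed by a first, reagent-controlled allylboration that also sets C5 and C6. Acid then unmasks the C9 aldehyde, and an intramolecular allylboration closes the carbocycle as the last ring, setting C9 and C10 by relay from C5.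

Key step: step 8

Remark: elemane numbering is used throughout (ring C5–C10; vinyl C1=C2; acrolein C3/C4/C15; lactone O–C12(=O)–C11(=C13)–C7–C8); the phosphonate-bearing carbon C11 of compounds 6–21 is epimerisable and becomes sp2 in step 12, so it is carried as an epimer mixture and drawn as the more stable 3,4-trans epimer.

Step 1
Reactants: 1 trimethyl phosphonoacetate; 2 allyl bromide
Product: 3 methyl 2-(dimethoxyphosphoryl)pent-4-enoate (racemic)
Conditions: NaH (1.0 equiv), THF, 0 °C → rt
Reagents that add atoms: none
Why: SN2 C-alkylation of the sodium phosphonoacetate carbanion should give the mono-allyl product; the new centre is racemic and is destroyed in step 12.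

Step 2
Reactants: 3 methyl 2-(dimethoxyphosphoryl)pent-4-enoate
Product: 4 methyl 2-(dimethoxyphosphoryl)-4-oxobutanoate (racemic)
Conditions: O3, CH2Cl2, −78 °C; then Me2S, −78 °C → rt
Reagents that add atoms: ozone [O-][O+]=O
Why: Ozonolysis with reductive work-up should cleave the only alkene to the aldehyde without touching the phosphonoacetate; no stereocentre is formed.

Step 3
Reactants: 4 methyl 2-(dimethoxyphosphoryl)-4-oxobutanoate; 5 2,2-dimethoxyacetaldehyde
Product: 7 dimethyl [(3S,4S,5R)-5-(dimethoxymethyl)-4-formyl-2-oxotetrahydrofuran-3-yl]phosphonate, via aldol adduct 6 (not isolated)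
Conditions: L-proline (20 mol %), 5 (3 equiv), DMF, 4 °C, slow addition of 4; then PPTS (10 mol %), 4 Å MS, toluene, 40 °C
Reagents that add atoms: none
Why: Proline-catalysed direct cross-aldol of the enamine of 4 with the non-enolisable acceptor 5 through the hydrogen-bonded chair transition state should give the anti adduct with C7 and C8 set by L-proline, and the γ-hydroxy ester then lactonises to the 4,5-cis lactone.

Step 4
Reactants: 8 3-[(tert-butyldimethylsilyl)oxy]propanal; 9 2-(triphenylphosphoranylidene)propanal
Product: 10 (E)-5-[(tert-butyldimethylsilyl)oxy]-2-methylpent-2-enal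
Conditions: toluene, 90 °C
Reagents that add atoms: none
Why: Wittig olefination with the stabilised formyl ylide should give the E trisubstituted enal under thermodynamic control of oxaphosphetane formation.

Step 5
Reactants: 10 (E)-5-[(tert-butyldimethylsilyl)oxy]-2-methylpent-2-enal
Product: 11 (E)-tert-butyldimethyl[(4-methylhex-3-en-5-yn-1-yl)oxy]silane
Conditions: TMSCHN2, n-BuLi, THF, −78 °C → rt
Reagents that add atoms: (trimethylsilyl)diazomethane C[Si](C)(C)C=[N+]=[N-]
Why: Colvin rearrangement (1,2-addition, Peterson-type loss of silanolate, loss of N2 and 1,2-hydride shift of the alkylidene carbene) should give the enyne with the E alkene unchanged.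

Step 6
Reactants: 11 (E)-tert-butyldimethyl[(4-methylhex-3-en-5-yn-1-yl)oxy]silane
Product: 12 tert-butyldimethyl{[(3E,5S)-4-methyl-5,6-bis(4,4,5,5-tetramethyl-1,3,2-dioxaborolan-2-yl)hex-3-en-1-yl]oxy}silane
Conditions: CuCl (5 mol %), chiral sulfonate-bearing imidazolinium salt (5 mol %), NaOt-Bu (20 mol %), B2pin2 (2.1 equiv), MeOH (3 equiv), THF, −15 °C
Reagents that add atoms: bis(pinacolato)diboron CC1(C)OB(OC1(C)C)B1OC(C)(C)C(C)(C)O1
Why: Copper-catalysed double protoboration of a terminal alkyne (boron to the terminal carbon, protonation, then enantioselective boryl-copper addition to the alkenylboronate with copper α to boron) should give the vicinal bis(boronate), the C1 centre being set by the chiral carbene ligand, whose enantiomer is chosen to deliver S.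

Step 7
Reactants: 7 lactone aldehyde; 12 (S)-bis(boronate)
Product: 14 6-O-acetyl (Z)-allylboronate (acetate of 13), via homoallylic alcohol 13 (not isolated)
Conditions: 12 (1.5 equiv), toluene, 40 °C, slow addition of 7; aq. NaHCO3 work-up; then Ac2O, pyridine, DMAP (cat.), CH2Cl2, 0 °C
Reagents that add atoms: acetic anhydride CC(=O)OC(C)=O
Why: Allylboration of the only aldehyde by the secondary allylic boronate through a chair Zimmerman–Traxler transition state (α-CH2Bpin axial, hence the Z alkene and a new primary allylboronate; E γ-substituent equatorial, hence the anti C5/C6 relationship) should set C5 and C6 under control of the S reagent on the Felkin face of 7, and immediate acetylation blocks translactonisation.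

Step 8
Reactants: 14 6-O-acetyl (Z)-allylboronate
Product: 17 6-O-acetyl-9,15-dihydroxy phosphono lactone with the cyclohexane closed, via hydroxy aldehyde 15 (not isolated), via cyclic O-boryl ether 16 (not isolated)
Conditions: TFA/H2O (9:1), CH2Cl2 (0.01 M), 0 °C → rt; aq. NaHCO3
Reagents that add atoms: water O
Why: Aqueous acid hydrolyses the acyloxy-deactivated dimethyl acetal (and the silyl ether), and the liberated C9 aldehyde should be captured at once by the tethered (Z)-γ,γ-disubstituted allylboronate in an intramolecular allylboration (boron moves from C2 to O9, C10 bonds to C9, C1=C2 becomes the vinyl group), the O-boryl ether 16 being hydrolysed in the medium. The closest known reaction type is the acetal-unmasking intramolecular allylboration of ω-oxo allylboronates, which is also the ring-closing second stage of bis(boronate) double allylations. The six-membered carbocycle C5–C10 closes by C9–C10 bond formation in a chair Zimmerman–Traxler transition state cis-fused to the forming ring, with C10 as the nucleophilic γ-carbon and the C9 carbonyl as electrophile. C10 is controlled by allylic 1,3-strain across the Z-configured C1=C10 bond: H5 lies in the alkene plane toward C2, so the aldehyde, tethered through C6, attacks the face anti to the C5 side chain and the methyl group ends cis to that chain. C9 is controlled by the Z geometry fixed in step 7: C5 is pseudo-axial and C8 equatorial in the chair, so O9 ends cis to the vinyl group, which is also the Felkin-type face of the α-acyloxy aldehyde. The step needs intramolecular capture to outrun protodeboronation and intermolecular allylation; high dilution, the acid-tolerant pinacol boronate and the proximity of C9 to C10 should secure this.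

Step 9
Reactants: 17 6-O-acetyl-9,15-dihydroxy phosphono lactone
Product: 18 15-aldehyde (C5–CH2–CHO)
Conditions: TEMPO (10 mol %), PhI(OAc)2 (1.2 equiv), CH2Cl2, rt
Reagents that add atoms: none
Why: Oxoammonium (TEMPO) oxidation should convert the primary alcohol selectively, the hindered secondary C9 alcohol next to quaternary C10 reacting far more slowly; no stereocentre changes.

Step 10
Reactants: 18 15-aldehyde
Product: 19 2-substituted acrolein (C5–C4(=C3H2)–C15HO)
Conditions: 37 % aq. HCHO, pyrrolidine (10 mol %), propionic acid (10 mol %), i-PrOH, 45 °C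
Reagents that add atoms: formaldehyde C=O
Why: Amine-catalysed Mannich condensation and elimination (α-methylenation of an aldehyde) should install C3 on C4, which has no stereocentre, under buffered conditions that leave the phosphonate untouched.

Step 11
Reactants: 19 2-substituted acrolein; 20 angelic acid
Product: 21 9-O-angeloyl phosphono lactone
Conditions: 20, 2,4,6-trichlorobenzoyl chloride, Et3N, toluene, rt; then 19, DMAP, toluene, 60 °C
Reagents that add atoms: none
Why: Yamaguchi esterification through the mixed anhydride should acylate the hindered C9 alcohol with retention at C9 and of the Z geometry of the angelate, and it is placed before the lactone methylenation so that no free C9 hydroxyl can add to the methylene lactone.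

Step 12
Reactants: 21 9-O-angeloyl phosphono lactone
Product: 22 target
Conditions: 37 % aq. HCHO, K2CO3, THF, 0 °C → rt
Reagents that add atoms: formaldehyde C=O
Why: Horner–Wadsworth–Emmons methylenation of the α-phosphono lactone with formaldehyde under mild carbonate base should give the α-methylene lactone, both C11 epimers converging and the esters surviving the short exposure.

**Compound list**

1 | trimethyl phosphonoacetate | COC(=O)CP(=O)(OC)OC | starting material
2 | allyl bromide | C=CCBr | starting material
3 | methyl 2-(dimethoxyphosphoryl)pent-4-enoate (racemic) | C=CCC(C(=O)OC)P(=O)(OC)OC | intermediate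
4 | methyl 2-(dimethoxyphosphoryl)-4-oxobutanoate (racemic) | O=CCC(C(=O)OC)P(=O)(OC)OC | intermediate
5 | 2,2-dimethoxyacetaldehyde | COC(OC)C=O | starting material
6 | methyl (3S,4R)-2-(dimethoxyphosphoryl)-3-formyl-4-hydroxy-5,5-dimethoxypentanoate (anti aldol adduct, C2 epimers) | COC(OC)[C@H](O)[C@@H](C=O)C(C(=O)OC)P(=O)(OC)OC | intermediate
7 | dimethyl [(3S,4S,5R)-5-(dimethoxymethyl)-4-formyl-2-oxotetrahydrofuran-3-yl]phosphonate (4,5-cis lactone; C7–CHO, C8–CH(OMe)2) | COC(OC)[C@@H]1OC(=O)[C@@H](P(=O)(OC)OC)[C@@H]1C=O | intermediate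
8 | 3-[(tert-butyldimethylsilyl)oxy]propanal | O=CCCO[Si](C)(C)C(C)(C)C | starting material
9 | 2-(triphenylphosphoranylidene)propanal | CC(C=O)=P(c1ccccc1)(c1ccccc1)c1ccccc1 | starting material
10 | (E)-5-[(tert-butyldimethylsilyl)oxy]-2-methylpent-2-enal | O=C/C(C)=C/CCO[Si](C)(C)C(C)(C)C | intermediate
11 | (E)-tert-butyldimethyl[(4-methylhex-3-en-5-yn-1-yl)oxy]silane | C#C/C(C)=C/CCO[Si](C)(C)C(C)(C)C | intermediate
12 | tert-butyldimethyl{[(3E,5S)-4-methyl-5,6-bis(4,4,5,5-tetramethyl-1,3,2-dioxaborolan-2-yl)hex-3-en-1-yl]oxy}silane | B1(OC(C)(C)C(C)(C)O1)C[C@H](B2OC(C)(C)C(C)(C)O2)/C(C)=C/CCO[Si](C)(C)C(C)(C)C | intermediate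
13 | homoallylic alcohol: lactone of 7 with C6H(OH) bonded to C5H; C5 carries CH2CH2OTBS and the (Z)-C10(CH3)=C1H–C2H2Bpin unit; C5–C8 as in 22 | COC(OC)[C@@H]1OC(=O)[C@@H](P(=O)(OC)OC)[C@@H]1[C@@H](O)[C@@H](CCO[Si](C)(C)C(C)(C)C)/C(C)=C\CB2OC(C)(C)C(C)(C)O2 | intermediate
14 | 6-O-acetate of 13 (cyclisation precursor) | COC(OC)[C@@H]1OC(=O)[C@@H](P(=O)(OC)OC)[C@@H]1[C@@H](OC(C)=O)[C@@H](CCO[Si](C)(C)C(C)(C)C)/C(C)=C\CB2OC(C)(C)C(C)(C)O2 | intermediate
15 | hydroxy aldehyde: 14 with C9 as CHO and C15 as CH2OH | O=C[C@@H]1OC(=O)[C@@H](P(=O)(OC)OC)[C@@H]1[C@@H](OC(C)=O)[C@@H](CCO)/C(C)=C\CB2OC(C)(C)C(C)(C)O2 | intermediate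
16 | cyclic O-boryl ether: cyclohexane closed, O9–Bpin | C=C[C@]1(C)[C@H](OB3OC(C)(C)C(C)(C)O3)[C@@H]2OC(=O)[C@@H](P(=O)(OC)OC)[C@@H]2[C@@H](OC(C)=O)[C@H]1CCO | intermediate
17 | 6-O-acetyl-9,15-dihydroxy phosphono lactone: cis-fused 8,12-lactone on cyclohexane C5–C10; C10 methyl and vinyl, C9–OH, C6–OAc, C5–CH2CH2OH, C11–P(O)(OMe)2; ring centres as in 22 | C=C[C@]1(C)[C@H](O)[C@@H]2OC(=O)[C@@H](P(=O)(OC)OC)[C@@H]2[C@@H](OC(C)=O)[C@H]1CCO | intermediate
18 | 15-aldehyde: 17 with C5–CH2–CHO | C=C[C@]1(C)[C@H](O)[C@@H]2OC(=O)[C@@H](P(=O)(OC)OC)[C@@H]2[C@@H](OC(C)=O)[C@H]1CC=O | intermediate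
19 | 2-substituted acrolein: 18 with C5–C(=CH2)–CHO | C=C[C@]1(C)[C@H](O)[C@@H]2OC(=O)[C@@H](P(=O)(OC)OC)[C@@H]2[C@@H](OC(C)=O)[C@H]1C(=C)C=O | intermediate
20 | angelic acid, (Z)-2-methylbut-2-enoic acid | C/C=C(/C)C(=O)O | starting material
21 | 9-O-angeloyl phosphono lactone | C=C[C@]1(C)[C@H](OC(=O)/C(C)=C\C)[C@@H]2OC(=O)[C@@H](P(=O)(OC)OC)[C@@H]2[C@@H](OC(C)=O)[C@H]1C(=C)C=O | intermediate
22 | target (5R,6S,7R,8R,9S,10S) | C=C[C@]1(C)[C@H](OC(=O)/C(C)=C\C)[C@@H]2OC(=O)C(=C)[C@@H]2[C@@H](OC(C)=O)[C@H]1C(=C)C=O | target

**Total step count:** 12. **Longest linear sequence:** 9 steps (1, 2, 3, 7–12; the branch 4, 5, 6, 7–12 is equally long).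

**Steps most likely to fail**

Step 8 (key step). The allyl–boron bond may be protonated off in the acid before the deactivated acetal is unmasked. The allylboronate may also capture the oxocarbenium ion and leave a C9 methyl ether, or the closure may leak through a boat transition state with loss of facial selectivity. The fallback sets out from 14 and comes back at 17. The allyl–boron bond is oxidised with NaBO3·4H2O (THF/H2O, rt) to the (Z)-allylic alcohol F1, which CBr4/PPh3 (CH2Cl2, 0 °C) converts into the (Z)-allylic bromide F2. TFA/H2O then unmasks acetal and silyl ether to give the bromo hydroxy aldehyde F3. CrCl2 (divalent chromium, THF/DMF, rt, high dilution) closes the same C9–C10 bond by an intramolecular Nozaki–Hiyama allylation through the γ-carbon C10 to give 17.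

Step 7. The hindered α-substituted boronate may add slowly, and during that time the β-acyloxy aldehyde 7 can eliminate the lactone carboxylate or epimerise at C7; the newly formed primary allylboronate may also add to a second molecule of 7. The fallback sets out from 6 and 12 and comes back at 14. The crude aldol adduct 6 is silylated before lactonisation (TESCl, imidazole, DMF, 0 °C) to give the β-silyloxy aldehyde F4, which has no leaving group β to the formyl group. Allylboration of F4 with 12 (toluene, 40 °C) and acetylation of the crude alcohol give the open-chain acetate F5. PPTS in MeOH (0 °C) removes the triethylsilyl group, and PPTS in toluene (40 °C) closes the lactone to give 14, still before the carbocycle is formed.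

Step 6. The second boryl-copper addition to the conjugated dienylboronate may run with poor site control (1,4- or 1,6-addition) or low enantioselectivity. The fallback sets out from 10 and comes back at 14. Wittig methylenation of 10 (Ph3P=CH2, THF, 0 °C) gives the (E)-diene F6. Phosphine-free Pt(dba)2 (zerovalent platinum, 3 mol %) with B2pin2 in toluene at rt adds both boron atoms to the terminal alkene to give the racemic bis(boronate) F7. Three equivalents of F7 are used under the conditions of step 7, where the Felkin preference of 7 should consume the matched S enantiomer faster (mutual kinetic resolution), and the minor diastereomer is removed by chromatography of 14.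

**Further compounds**

F1 | step 8 | (Z)-allylic alcohol from 14 (C2–OH in place of C2–Bpin) | COC(OC)[C@@H]1OC(=O)[C@@H](P(=O)(OC)OC)[C@@H]1[C@@H](OC(C)=O)[C@@H](CCO[Si](C)(C)C(C)(C)C)/C(C)=C\CO
F2 | step 8 | (Z)-allylic bromide | COC(OC)[C@@H]1OC(=O)[C@@H](P(=O)(OC)OC)[C@@H]1[C@@H](OC(C)=O)[C@@H](CCO[Si](C)(C)C(C)(C)C)/C(C)=C\CBr
F3 | step 8 | bromo hydroxy aldehyde (C9 CHO, C15 CH2OH) | O=C[C@@H]1OC(=O)[C@@H](P(=O)(OC)OC)[C@@H]1[C@@H](OC(C)=O)[C@@H](CCO)/C(C)=C\CBr
F4 | step 7 | 4-O-triethylsilyl ether of aldol adduct 6 | COC(OC)[C@H](O[Si](CC)(CC)CC)[C@@H](C=O)C(C(=O)OC)P(=O)(OC)OC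
F5 | step 7 | open-chain 6-O-acetyl 8-O-triethylsilyl (Z)-allylboronate methyl ester | COC(OC)[C@H](O[Si](CC)(CC)CC)[C@H](C(C(=O)OC)P(=O)(OC)OC)[C@@H](OC(C)=O)[C@@H](CCO[Si](C)(C)C(C)(C)C)/C(C)=C\CB1OC(C)(C)C(C)(C)O1
F6 | step 6 | (E)-tert-butyldimethyl[(4-methylhexa-3,5-dien-1-yl)oxy]silane | C=C/C(C)=C/CCO[Si](C)(C)C(C)(C)C
F7 | step 6 | racemic 12 | B1(OC(C)(C)C(C)(C)O1)CC(B2OC(C)(C)C(C)(C)O2)/C(C)=C/CCO[Si](C)(C)C(C)(C)C
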